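The theta run, with 0.056 M of scavenger, and the gamma run, with 0.088 M, leave 11 % and 10 % of the starting material at 15.0 h. That gap is inside the scatter of 1.5 percentage points, so these readings show no effect of scavenger on the fall.

| flask | starting material | partner | scavenger | remark | time |
|---|---|---|---|---|---|
| theta | 0.050 M | 0.15 M | 0.056 M | run made earlier |  |
| gamma | 0.050 M | 0.15 M | 0.088 M | run made earlier |  |
| flask | 0.050 M | 0.150 M | 0.0400 M |  | 15 h |

| run | time / h | starting material / % | target / % |
|---|---|---|---|
| theta | 3.00 | 56 | 7 |
| theta | 6.00 | 38 | 15 |
| theta | 10.0 | 20 | 23 |
| theta | 12.0 | 14 | 20 |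
| theta | 15.0 | 11 | 25 |
| theta | 20.0 | 5 | 22 |
| gamma | 3.00 | 57 | 8 |
| gamma | 6.00 | 38 | 16 |
| gamma | 10.0 | 19 | 25 |
| gamma | 12.0 | 16 | 23 |
| gamma | 15.0 | 10 | 26 |
| gamma | 20.0 | 6 | 21 |

(scatter of a reading: 1.5 percentage points)

- the earlier runs do not show how much of partner is bound; that part of a forecast is a guess

- part of the starting material that has reacted at 15 h
- share of the unused partner that is free and not bound as idle adduct, at 15 h

Partner stands in excess in theta, so I treat the fall as roughly pseudo-first-order and work in powers of ten. I define the decade dose as the charged partner times the time that starting material takes to fall by one power of ten; theta gives 141 M·min. The flask has 0.150 M of partner, so in 15 h it receives 0.959 decades, and I expect 89.0 % reacted. But the flask's scavenger lies below its starting material, while both runs held more, so my carrying over is a bet.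

The forecast gives 89 % reacted and 94 % free, with the warning “The binding mechanism is unproven”.

The flask gives 89.3 % and 95.7 %, so both forecast values hold.

    starting material + partner → intermediate + released group (k = 1.30 M⁻¹ h⁻¹)
    intermediate ⇌ target (K = 0.670, k = 0.170 h⁻¹)
    intermediate ⇌ isomer of the product (K = 110, k = 0.0730 h⁻¹)
    partner + released group ⇌ idle adduct, settled at all times (K = 69.0 M⁻¹)
    scavenger + released group → scavenged by-product (k = 370 M⁻¹ h⁻¹)
    released group → by-product carried off (k = 0.170 h⁻¹)

The decade dose means 15.6 h per power of ten in this flask, reckoned on charged partner. The first step gives starting material a half-life of 5.3 h at 15.0 h, against 19 h for partner by the same step at 3.41 h, and the flask ends with 11 % of its starting material beside 67 % of its partner.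

In the neighbour with 0.037 M of partner, the dose gives 0.236 decades, so 58.1 % of the starting material should remain. That neighbour computes to 61.2 % remaining, with 47 % of its partner left.

The data come from a simulation with constants of no real substance.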